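**Retrosynthetic overview** (labdane numbering: ring A = C1–C5 + C10, ring B = C5–C10, side chain C11 onward on C9)
- Side chain last: the 15Z alkene from an enyne (cis-semi-reduction), the enyne–butenolide bond by Sonogashira coupling, and C9–C11 by Negishi coupling of a C8=C9 enol triflate with an alkylzinc reagent cut from an E-alkylidene butyrolactone (which carries the 13E geometry).
- Enabling feature: ring B has its only functionality at C8=C9, and C9 sits between the quaternary C10 and C8. Read as the enol triflate of a C9 ketone, both α-carbons (C10, C8) are nucleophiles, and the remaining ring-B carbons C5–C6–C7 are an enal (C5 electrophilic β-carbon, C7 carbonyl).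
- Key disconnection: both carbocycles at once from an acyclic keto enal by an amine-catalysed Michael/aldol condensation; C10→C5 closes ring A first and sets C5 and C10, then C8→C7 closes ring B.
- The keto enal comes from methyl 3,3-dimethylpent-4-enoate, 2-methylpent-1-en-3-one and crotonaldehyde (conjugate addition, cross-metathesis); the butenolide ring is bought.

Key step: step 5

Remark: all compounds marked as starting materials are taken to be catalogue compounds; nothing in this route has been run, so every outcome below is a prediction.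

Step 1
Reactants: 1 methyl 3,3-dimethylpent-4-enoate
Product: 2 3,3-dimethylpent-4-en-1-ol
Conditions: LiAlH4, Et2O, 0 °C to rt; aq. NaOH work-up
Reagents that add atoms: none
Why: LiAlH4 reduction of an ester to the primary alcohol; the isolated vinyl group is inert and no stereocentre is involved.

Step 2
Reactants: 2 3,3-dimethylpent-4-en-1-ol
Product: 3 5-bromo-3,3-dimethylpent-1-ene
Conditions: CBr4, PPh3, CH2Cl2, 0 °C to rt
Reagents that add atoms: carbon tetrabromide, BrC(Br)(Br)Br
Why: Appel bromination (SN2 displacement of the alkoxyphosphonium ion by bromide) at an unhindered primary carbon.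

Step 3
Reactants: 3 5-bromo-3,3-dimethylpent-1-ene; 4 2-methylpent-1-en-3-one
Product: 7 rac-4,8,8-trimethyldec-9-en-3-one, via Grignard reagent 5 (not isolated), via silyl enol ether 6 (not isolated)
Conditions: Mg, THF, rt; then CuBr·SMe2 (10 mol%), Me3SiCl, 4, THF, −78 °C; then 1 M HCl
Reagents that add atoms: none
Why: Copper-catalysed, Me3SiCl-accelerated conjugate addition of a primary Grignard reagent to the unsubstituted β-carbon of the enone, then hydrolysis of the silyl enol ether on work-up; the α-stereocentre forms as a racemate, which is immaterial because step 5 enolises it.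

Step 4
Reactants: 7 rac-4,8,8-trimethyldec-9-en-3-one; 8 (E)-but-2-enal
Product: 9 rac-(2E)-4,4,8-trimethyl-9-oxoundec-2-enal
Conditions: 8 (5 equiv), second-generation Hoveyda–Grubbs catalyst (5 mol%), CH2Cl2, 40 °C
Reagents that add atoms: none
Why: Olefin cross-metathesis with excess crotonaldehyde should give the E-enal under thermodynamic control; the quaternary allylic carbon of 7 slows the reaction but suppresses homodimerisation, and the ketone is a spectator.

Step 5
Reactants: 9 rac-(2E)-4,4,8-trimethyl-9-oxoundec-2-enal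
Product: 12 (4aS,8aS)-2,5,5,8a-tetramethyl-4a,5,6,7,8,8a-hexahydronaphthalen-1(4H)-one, via keto aldehyde 10 (not isolated), via aldol 11 (not isolated)
Conditions: (S)-2-[bis(3,5-bis(trifluoromethyl)phenyl)(trimethylsilyloxy)methyl]pyrrolidine (20 mol%), PhCO2H (20 mol%), toluene, 40 °C; then p-TsOH·H2O (20 mol%), 80 °C
Reagents that add atoms: none
Why: Proposed new method: the amine condenses with the enal to an E-iminium ion, the acid-equilibrated, more substituted enol of the C9 ketone (C10=C9) adds through C10 to the β-carbon C5 and closes ring A (6-(enolexo)-exo-trig Michael addition) to give 10, and after hydrolysis the ketone enolises toward C8, the only α-position left with hydrogens, and condenses with the C7 aldehyde (6-(enolendo)-exo-trig aldol, then dehydration) to close ring B as the conjugated enone. The closest known reactions are the iminium-catalysed Michael/aldol-condensation cascades of enals with β-keto esters and the acid-catalysed enol Michael additions of α-branched ketones that build quaternary centres; the addition of an unactivated α-branched ketone enol to an iminium ion is the unprecedented element, made plausible by the intramolecular six-ring closure. C5 should be set by the catalyst, whose diarylsilyloxymethyl group shields one face of the s-trans iminium ion so that C10 adds to the face that leads to 5S, the sense known for carbon nucleophiles with the (S)-catalyst. C10 should be set relative to C5 in a chair transition state with the iminium-bearing vinyl group equatorial and the small C10 methyl pseudo-axial, which places the C9 acyl branch and the C6 chain trans and leads to the trans-fused bicycle. The step needs C10 and not C8 to attack C5, which the tether secures because attack through C8 would close an eight-membered ring; the gem-dimethyl group at C4 favours the closure (Thorpe–Ingold effect) and, having no γ-hydrogen, excludes dienamine formation from the enal. Dehydration is driven by conjugation and removes the two aldol stereocentres, so only C5 and C10 remain, and neither is epimerisable afterwards.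

Step 6
Reactants: 12 (4aS,8aS)-2,5,5,8a-tetramethyl-4a,5,6,7,8,8a-hexahydronaphthalen-1(4H)-one
Product: 14 (4aS,8aS)-2,5,5,8a-tetramethyl-3,4,4a,5,6,7,8,8a-octahydronaphthalen-1-yl trifluoromethanesulfonate, via lithium enolate 13 (not isolated)
Conditions: LiBH(s-Bu)3, THF, −78 °C; then PhNTf2, −78 °C to rt
Reagents that add atoms: N-phenylbis(trifluoromethanesulfonimide), O=S(=O)(N(c1ccccc1)S(=O)(=O)C(F)(F)F)C(F)(F)F
Why: 1,4-Reduction of the β-unsubstituted α-methyl cyclohexenone by the bulky borohydride (as known for carvone) should give the C8=C9 enolate regiospecifically and N-phenyltriflimide traps it on oxygen; no stereocentre is formed and none is epimerisable.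

Step 7
Reactants: 15 3-(triphenyl-λ5-phosphanylidene)oxolan-2-one; 16 3-(triisopropylsilyl)prop-2-ynal
Product: 17 (3E)-3-[3-(triisopropylsilyl)prop-2-yn-1-ylidene]oxolan-2-one
Conditions: CH2Cl2, rt
Reagents that add atoms: none
Why: Wittig olefination with a stabilised ylide should give the E-alkylidene lactone (alkyne trans to the carbonyl group, cis to the ring CH2), which is the geometry needed for the C13=C14 bond.

Step 8
Reactants: 17 (3E)-3-[3-(triisopropylsilyl)prop-2-yn-1-ylidene]oxolan-2-one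
Product: 20 ethyl (2E)-2-(2-iodoethyl)-5-(triisopropylsilyl)pent-2-en-4-ynoate, via silyl ester 18 (not isolated), via iodo acid 19 (not isolated)
Conditions: Me3SiI, CH2Cl2, 0 °C to rt; then EtOH, rt
Reagents that add atoms: iodotrimethylsilane, C[Si](C)(C)I; ethanol, CCO
Why: Iodotrimethylsilane opens the lactone by O-silylation and SN2 attack of iodide at the O–CH2 carbon, and ethanolysis with in situ Fischer esterification of the freed acid gives the ethyl ester; the alkene geometry and the hindered alkynylsilane should be unaffected.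

Step 9
Reactants: 20 ethyl (2E)-2-(2-iodoethyl)-5-(triisopropylsilyl)pent-2-en-4-ynoate; 14 (4aS,8aS)-2,5,5,8a-tetramethyl-3,4,4a,5,6,7,8,8a-octahydronaphthalen-1-yl trifluoromethanesulfonate
Product: 22 ethyl (2E)-2-{2-[(4aS,8aS)-2,5,5,8a-tetramethyl-3,4,4a,5,6,7,8,8a-octahydronaphthalen-1-yl]ethyl}-5-(triisopropylsilyl)pent-2-en-4-ynoate, via alkylzinc iodide 21 (not isolated)
Conditions: Zn dust (activated with BrCH2CH2Br and Me3SiCl), LiCl, THF, 35 °C; then 14, Pd(OAc)2 (5 mol%), SPhos (10 mol%), THF/NMP, 60 °C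
Reagents that add atoms: none
Why: Negishi coupling: zinc insertion into the primary C–I bond tolerates the enoate and the alkynylsilane, and a palladium catalyst with a bulky biaryl phosphine should couple the primary alkylzinc iodide with the hindered alkenyl triflate, keeping the C8=C9 position and the E geometry.

Step 10
Reactants: 22 ethyl (2E)-2-{2-[(4aS,8aS)-2,5,5,8a-tetramethyl-3,4,4a,5,6,7,8,8a-octahydronaphthalen-1-yl]ethyl}-5-(triisopropylsilyl)pent-2-en-4-ynoate
Product: 23 (2E)-2-{2-[(4aS,8aS)-2,5,5,8a-tetramethyl-3,4,4a,5,6,7,8,8a-octahydronaphthalen-1-yl]ethyl}-5-(triisopropylsilyl)pent-2-en-4-yn-1-ol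
Conditions: i-Bu2AlH (2.5 equiv), CH2Cl2, −78 °C; aq. potassium sodium tartrate work-up
Reagents that add atoms: none
Why: i-Bu2AlH reduces the conjugated ester in a 1,2-fashion to the allylic alcohol at low temperature and leaves the silylalkyne and both alkenes untouched.

Step 11
Reactants: 23 (2E)-2-{2-[(4aS,8aS)-2,5,5,8a-tetramethyl-3,4,4a,5,6,7,8,8a-octahydronaphthalen-1-yl]ethyl}-5-(triisopropylsilyl)pent-2-en-4-yn-1-ol
Product: 24 (2E)-2-{2-[(4aS,8aS)-2,5,5,8a-tetramethyl-3,4,4a,5,6,7,8,8a-octahydronaphthalen-1-yl]ethyl}pent-2-en-4-yn-1-ol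
Conditions: n-Bu4NF, THF, 0 °C
Reagents that add atoms: none
Why: Fluoride-mediated protodesilylation of the alkynylsilane frees the terminal alkyne under conditions that the allylic alcohol and the alkenes tolerate.

Step 12
Reactants: 24 (2E)-2-{2-[(4aS,8aS)-2,5,5,8a-tetramethyl-3,4,4a,5,6,7,8,8a-octahydronaphthalen-1-yl]ethyl}pent-2-en-4-yn-1-ol; 25 4-bromofuran-2(5H)-one
Product: 26 4-[(3E)-4-(hydroxymethyl)-6-[(4aS,8aS)-2,5,5,8a-tetramethyl-3,4,4a,5,6,7,8,8a-octahydronaphthalen-1-yl]hex-3-en-1-yn-1-yl]furan-2(5H)-one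
Conditions: PdCl2(PPh3)2 (5 mol%), CuI (10 mol%), Et3N, THF, rt
Reagents that add atoms: none
Why: Sonogashira coupling of the terminal enyne with the vinylogous acyl bromide, a known route to 4-alkynyl butenolides, should proceed under mild amine conditions in the presence of the free alcohol.

Step 13
Reactants: 26 4-[(3E)-4-(hydroxymethyl)-6-[(4aS,8aS)-2,5,5,8a-tetramethyl-3,4,4a,5,6,7,8,8a-octahydronaphthalen-1-yl]hex-3-en-1-yn-1-yl]furan-2(5H)-one
Product: 27 4-[(1Z,3E)-4-(hydroxymethyl)-6-[(4aS,8aS)-2,5,5,8a-tetramethyl-3,4,4a,5,6,7,8,8a-octahydronaphthalen-1-yl]hexa-1,3-dien-1-yl]furan-2(5H)-one (CNP0232848.4)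
Conditions: Zn dust activated with Cu(OAc)2 and AgNO3, MeOH/H2O, rt, dark
Reagents that add atoms: none
Why: Cis-semi-reduction with a zinc–copper–silver couple is selective for alkynes conjugated on both sides and should deliver the 15Z alkene by syn addition of hydrogen, leaving the 13E alkene, the ring alkene and the butenolide untouched.

**Compound list**
1 | methyl 3,3-dimethylpent-4-enoate | COC(=O)CC(C)(C)C=C | starting material
2 | 3,3-dimethylpent-4-en-1-ol | OCCC(C)(C)C=C | intermediate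
3 | 5-bromo-3,3-dimethylpent-1-ene | BrCCC(C)(C)C=C | intermediate
4 | 2-methylpent-1-en-3-one | CCC(=O)C(C)=C | starting material
5 | (3,3-dimethylpent-4-en-1-yl)magnesium bromide | C=CC(C)(C)CC[Mg]Br | intermediate
6 | trimethyl[(4,8,8-trimethyldeca-3,9-dien-3-yl)oxy]silane (E/Z mixture) | CCC(O[Si](C)(C)C)=C(C)CCCC(C)(C)C=C | intermediate
7 | rac-4,8,8-trimethyldec-9-en-3-one | CCC(=O)C(C)CCCC(C)(C)C=C | intermediate
8 | (E)-but-2-enal | C/C=C/C=O | starting material
9 | rac-(2E)-4,4,8-trimethyl-9-oxoundec-2-enal | CCC(=O)C(C)CCCC(C)(C)/C=C/C=O | intermediate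
10 | 2-[(1S,6S)-2,2,6-trimethyl-6-propanoylcyclohexyl]acetaldehyde | CCC(=O)[C@@]1(C)CCCC(C)(C)[C@@H]1CC=O | intermediate
11 | (4aS,8aS)-3-hydroxy-2,5,5,8a-tetramethyloctahydronaphthalen-1(2H)-one (mixture at C2 and C3) | CC1C(O)C[C@H]2C(C)(C)CCC[C@]2(C)C1=O | intermediate
12 | (4aS,8aS)-2,5,5,8a-tetramethyl-4a,5,6,7,8,8a-hexahydronaphthalen-1(4H)-one | CC1=CC[C@H]2C(C)(C)CCC[C@]2(C)C1=O | intermediate
13 | lithium (4aS,8aS)-2,5,5,8a-tetramethyl-3,4,4a,5,6,7,8,8a-octahydronaphthalen-1-olate | CC1=C(O[Li])[C@@]2(C)CCCC(C)(C)[C@@H]2CC1 | intermediate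
14 | (4aS,8aS)-2,5,5,8a-tetramethyl-3,4,4a,5,6,7,8,8a-octahydronaphthalen-1-yl trifluoromethanesulfonate | CC1=C(OS(=O)(=O)C(F)(F)F)[C@@]2(C)CCCC(C)(C)[C@@H]2CC1 | intermediate
15 | 3-(triphenyl-λ5-phosphanylidene)oxolan-2-one | O=C1OCCC1=P(c1ccccc1)(c1ccccc1)c1ccccc1 | starting material
16 | 3-(triisopropylsilyl)prop-2-ynal | CC(C)[Si](C#CC=O)(C(C)C)C(C)C | starting material
17 | (3E)-3-[3-(triisopropylsilyl)prop-2-yn-1-ylidene]oxolan-2-one | CC(C)[Si](C#C/C=C1\CCOC1=O)(C(C)C)C(C)C | intermediate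
18 | trimethylsilyl (2E)-2-(2-iodoethyl)-5-(triisopropylsilyl)pent-2-en-4-ynoate | C[Si](C)(C)OC(=O)/C(CCI)=C/C#C[Si](C(C)C)(C(C)C)C(C)C | intermediate
19 | (2E)-2-(2-iodoethyl)-5-(triisopropylsilyl)pent-2-en-4-ynoic acid | OC(=O)/C(CCI)=C/C#C[Si](C(C)C)(C(C)C)C(C)C | intermediate
20 | ethyl (2E)-2-(2-iodoethyl)-5-(triisopropylsilyl)pent-2-en-4-ynoate | CCOC(=O)/C(CCI)=C/C#C[Si](C(C)C)(C(C)C)C(C)C | intermediate
21 | [(3E)-3-(ethoxycarbonyl)-6-(triisopropylsilyl)hex-3-en-5-yn-1-yl]zinc iodide | CCOC(=O)/C(CC[Zn]I)=C/C#C[Si](C(C)C)(C(C)C)C(C)C | intermediate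
22 | ethyl (2E)-2-{2-[(4aS,8aS)-2,5,5,8a-tetramethyl-3,4,4a,5,6,7,8,8a-octahydronaphthalen-1-yl]ethyl}-5-(triisopropylsilyl)pent-2-en-4-ynoate | CC1=C(CC/C(=C\C#C[Si](C(C)C)(C(C)C)C(C)C)C(=O)OCC)[C@@]2(C)CCCC(C)(C)[C@@H]2CC1 | intermediate
23 | (2E)-2-{2-[(4aS,8aS)-2,5,5,8a-tetramethyl-3,4,4a,5,6,7,8,8a-octahydronaphthalen-1-yl]ethyl}-5-(triisopropylsilyl)pent-2-en-4-yn-1-ol | CC1=C(CC/C(=C\C#C[Si](C(C)C)(C(C)C)C(C)C)CO)[C@@]2(C)CCCC(C)(C)[C@@H]2CC1 | intermediate
24 | (2E)-2-{2-[(4aS,8aS)-2,5,5,8a-tetramethyl-3,4,4a,5,6,7,8,8a-octahydronaphthalen-1-yl]ethyl}pent-2-en-4-yn-1-ol | CC1=C(CC/C(=C\C#C)CO)[C@@]2(C)CCCC(C)(C)[C@@H]2CC1 | intermediate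
25 | 4-bromofuran-2(5H)-one | BrC1=CC(=O)OC1 | starting material
26 | 4-[(3E)-4-(hydroxymethyl)-6-[(4aS,8aS)-2,5,5,8a-tetramethyl-3,4,4a,5,6,7,8,8a-octahydronaphthalen-1-yl]hex-3-en-1-yn-1-yl]furan-2(5H)-one | CC1=C(CC/C(=C\C#CC2=CC(=O)OC2)CO)[C@@]2(C)CCCC(C)(C)[C@@H]2CC1 | intermediate
27 | 4-[(1Z,3E)-4-(hydroxymethyl)-6-[(4aS,8aS)-2,5,5,8a-tetramethyl-3,4,4a,5,6,7,8,8a-octahydronaphthalen-1-yl]hexa-1,3-dien-1-yl]furan-2(5H)-one | CC1=C(CC/C(=C\C=C/C2=CC(=O)OC2)CO)[C@@]2(C)CCCC(C)(C)[C@@H]2CC1 | target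

Total step count: 13. Longest linear sequence: 11 steps (steps 1–6 and 9–13); steps 7–8 build the side-chain fragment.

**Steps most likely to fail**

Step 5. The ketone enol may add too slowly to the iminium ion, facial control may erode, or ring A may close to the cis-fused series. The fallback sets out from 7 and returns at 12, using a covalent chiral auxiliary and known reaction types. Cross-metathesis of 7 with methyl acrylate should give methyl (2E)-4,4,8-trimethyl-9-oxoundec-2-enoate F1. Condensation with (R)-1-phenylethylamine, the antipode predicted by the known topicity rule for an enamine with the C10 methyl cis to nitrogen, gives methyl (2E)-4,4,8-trimethyl-9-{[(1R)-1-phenylethyl]imino}undec-2-enoate F2. On heating, its more substituted secondary enamine tautomer should cyclise by an aza-ene-type Michael addition (ring A, C10 quaternary, trans) to methyl 2-[(1S,6S)-2,2,6-trimethyl-6-{N-[(1R)-1-phenylethyl]propanimidoyl}cyclohexyl]acetate F3. Aqueous acetic acid frees methyl 2-[(1S,6S)-2,2,6-trimethyl-6-propanoylcyclohexyl]acetate F4. KOt-Bu closes ring B by Claisen (Dieckmann-type) condensation to (4aS,8aS)-2,5,5,8a-tetramethylhexahydronaphthalene-1,3(2H,4H)-dione F5. Tf2O with 2,6-lutidine triflates the less hindered C7 oxygen to (4aS,8aS)-3,4a,8,8-tetramethyl-4-oxo-1,4,4a,5,6,7,8,8a-octahydronaphthalen-2-yl trifluoromethanesulfonate F6, and Pd(OAc)2/PPh3 with HCO2H/n-Bu3N reduces the triflate to 12.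

Step 9. Oxidative addition and transmetalation at the triflate flanked by the quaternary C10 may be slow, so that protodezincation or β-hydride loss of the alkyl partner wins. The fallback sets out from 14 and returns at 22 by putting the easier sp2–sp2 coupling first. Stille coupling of 14 with tributyl(vinyl)stannane (Pd(PPh3)4, LiCl) should give (4aS,8aS)-5-ethenyl-1,1,4a,6-tetramethyl-1,2,3,4,4a,7,8,8a-octahydronaphthalene F7. 9-BBN hydroborates the terminal vinyl carbon and NaOH/H2O2 gives 2-[(4aS,8aS)-2,5,5,8a-tetramethyl-3,4,4a,5,6,7,8,8a-octahydronaphthalen-1-yl]ethan-1-ol F8. I2/PPh3/imidazole gives (4aS,8aS)-5-(2-iodoethyl)-1,1,4a,6-tetramethyl-1,2,3,4,4a,7,8,8a-octahydronaphthalene F9. Alkylation of triethyl phosphonoacetate (NaH) gives ethyl 2-(diethoxyphosphoryl)-4-[(4aS,8aS)-2,5,5,8a-tetramethyl-3,4,4a,5,6,7,8,8a-octahydronaphthalen-1-yl]butanoate F10. Horner–Wadsworth–Emmons reaction of F10 with 16 (NaH, THF) gives 22 after removal of the Z isomer.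

Step 13. The alkyne may be over-reduced, or the dienyl butenolide may isomerise from Z to E during reduction and isolation. The fallback sets out from 24 and returns at 27, fixing the Z geometry before the butenolide is attached. N-Iodosuccinimide/AgNO3 gives (2E)-5-iodo-2-{2-[(4aS,8aS)-2,5,5,8a-tetramethyl-3,4,4a,5,6,7,8,8a-octahydronaphthalen-1-yl]ethyl}pent-2-en-4-yn-1-ol F11. Diimide from 2-nitrobenzenesulfonylhydrazide/Et3N cis-reduces the iodoalkyne to (2E,4Z)-5-iodo-2-{2-[(4aS,8aS)-2,5,5,8a-tetramethyl-3,4,4a,5,6,7,8,8a-octahydronaphthalen-1-yl]ethyl}penta-2,4-dien-1-ol F12. Stille coupling of F12 with 4-(tributylstannyl)furan-2(5H)-one (Pd2(dba)3, AsPh3, CuI) gives 27 with retention of the alkene geometry.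

Further compounds
F1 | step 5 | methyl (2E)-4,4,8-trimethyl-9-oxoundec-2-enoate | CCC(=O)C(C)CCCC(C)(C)/C=C/C(=O)OC
F2 | step 5 | methyl (2E)-4,4,8-trimethyl-9-{[(1R)-1-phenylethyl]imino}undec-2-enoate | CCC(=N[C@H](C)c1ccccc1)C(C)CCCC(C)(C)/C=C/C(=O)OC
F3 | step 5 | methyl 2-[(1S,6S)-2,2,6-trimethyl-6-{N-[(1R)-1-phenylethyl]propanimidoyl}cyclohexyl]acetate | CCC(=N[C@H](C)c1ccccc1)[C@@]1(C)CCCC(C)(C)[C@@H]1CC(=O)OC
F4 | step 5 | methyl 2-[(1S,6S)-2,2,6-trimethyl-6-propanoylcyclohexyl]acetate | CCC(=O)[C@@]1(C)CCCC(C)(C)[C@@H]1CC(=O)OC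
F5 | step 5 | (4aS,8aS)-2,5,5,8a-tetramethylhexahydronaphthalene-1,3(2H,4H)-dione | CC1C(=O)C[C@H]2C(C)(C)CCC[C@]2(C)C1=O
F6 | step 5 | (4aS,8aS)-3,4a,8,8-tetramethyl-4-oxo-1,4,4a,5,6,7,8,8a-octahydronaphthalen-2-yl trifluoromethanesulfonate | CC1=C(OS(=O)(=O)C(F)(F)F)C[C@H]2C(C)(C)CCC[C@]2(C)C1=O
F7 | step 9 | (4aS,8aS)-5-ethenyl-1,1,4a,6-tetramethyl-1,2,3,4,4a,7,8,8a-octahydronaphthalene | CC1=C(C=C)[C@@]2(C)CCCC(C)(C)[C@@H]2CC1
F8 | step 9 | 2-[(4aS,8aS)-2,5,5,8a-tetramethyl-3,4,4a,5,6,7,8,8a-octahydronaphthalen-1-yl]ethan-1-ol | CC1=C(CCO)[C@@]2(C)CCCC(C)(C)[C@@H]2CC1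
F9 | step 9 | (4aS,8aS)-5-(2-iodoethyl)-1,1,4a,6-tetramethyl-1,2,3,4,4a,7,8,8a-octahydronaphthalene | CC1=C(CCI)[C@@]2(C)CCCC(C)(C)[C@@H]2CC1
F10 | step 9 | ethyl 2-(diethoxyphosphoryl)-4-[(4aS,8aS)-2,5,5,8a-tetramethyl-3,4,4a,5,6,7,8,8a-octahydronaphthalen-1-yl]butanoate | CC1=C(CCC(C(=O)OCC)P(=O)(OCC)OCC)[C@@]2(C)CCCC(C)(C)[C@@H]2CC1
F11 | step 13 | (2E)-5-iodo-2-{2-[(4aS,8aS)-2,5,5,8a-tetramethyl-3,4,4a,5,6,7,8,8a-octahydronaphthalen-1-yl]ethyl}pent-2-en-4-yn-1-ol | CC1=C(CC/C(=C\C#CI)CO)[C@@]2(C)CCCC(C)(C)[C@@H]2CC1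
F12 | step 13 | (2E,4Z)-5-iodo-2-{2-[(4aS,8aS)-2,5,5,8a-tetramethyl-3,4,4a,5,6,7,8,8a-octahydronaphthalen-1-yl]ethyl}penta-2,4-dien-1-ol | CC1=C(CC/C(=C\C=C/I)CO)[C@@]2(C)CCCC(C)(C)[C@@H]2CC1
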